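**Retrosynthetic overview**
1. The C4 hydroxyl is set last, by borohydride reduction of the free (2R,3R)-dihydroflavonol. That ketone comes from a benzyl-protected (2R,3S,4S)-3,4-epoxyflavan by oxidative opening at C4 and hydrogenolysis.
2. Key disconnection: O1–C2 and C3–C4 of ring C are cut together. This leaves a salicylaldehyde (ring A with O1 and C4) and an enantiopure (E)-arylvinyl(dimethylamino)sulfoxonium salt (ring B with C2 and C3). In the forward direction it is an oxa-Michael / ylide–aldehyde / epoxide-closure cascade.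
3. Enabling feature: O1–C8a–C4a–C4 is an ortho-hydroxybenzaldehyde array on a hexasubstituted ring A, with nucleophilic O1 next to electrophilic C4 and no free ring carbon. The vicinal oxygens on C3 and C4 are the footprint of an opened 3,4-oxirane, so C2/C3 can enter as an electrophile/ylide pair and the formyl oxygen becomes O3.
4. Ring order: rings A and B are bought as benzaldehydes. Ring C and a temporary oxirane close in the key step, and the oxirane is opened in the next step.
5. The ring A pattern comes from 2,4,6-trihydroxybenzaldehyde by dibenzylation, dibromination and double methoxylation. The sulfur reagent comes from 3,4,5-tris(benzyloxy)benzaldehyde and a commercial sulfoximine.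

Key step: step 6

Assumption: the sulfur stereocentre is taken to steer step 6, and the route is written for the sulfoximine enantiomer that delivers (2R,3S,4S)-14; both enantiomers are equally available.

**Step 1**
Reactants: 1 2,4,6-trihydroxybenzaldehyde
Product: 2 2,4-bis(benzyloxy)-6-hydroxybenzaldehyde
Conditions: BnBr (2.05 equiv), K2CO3 (2.1 equiv), DMF, 0 °C to rt
Reagents that add atoms: benzyl bromide, BrCc1ccccc1
Why: Williamson ether synthesis that stops after two alkylations because the remaining ortho hydroxyl is held in a hydrogen bond to the formyl oxygen, and because the two ortho hydroxyls of 1 are equivalent only one dibenzyl ether can form.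

**Step 2**
Reactants: 2 2,4-bis(benzyloxy)-6-hydroxybenzaldehyde
Product: 3 2,4-bis(benzyloxy)-3,5-dibromo-6-hydroxybenzaldehyde
Conditions: NBS (2.1 equiv), CH2Cl2/MeCN, 0 °C, dark
Reagents that add atoms: N-bromosuccinimide, O=C1CCC(=O)N1Br
Why: Electrophilic aromatic bromination at the only two ring C–H positions, each of which is ortho or para to all three oxygen donors, while the unactivated benzyl rings stay untouched.

**Step 3**
Reactants: 3 2,4-bis(benzyloxy)-3,5-dibromo-6-hydroxybenzaldehyde
Product: 4 4,6-bis(benzyloxy)-2-hydroxy-3,5-dimethoxybenzaldehyde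
Conditions: NaOMe (excess), CuBr (20 mol %), DMF/MeOH, 110 °C; then 1 M HCl
Reagents that add atoms: sodium methoxide, C[O-].[Na+]
Why: Ullmann-type copper-catalysed methoxylation, the same double bromide-to-methoxide exchange that converts 3,5-dibromo-4-hydroxybenzaldehyde into syringaldehyde, run on the phenoxide of 3 whose charge shields the formyl group and the benzyl ethers from methoxide.

**Step 4**
Reactants: 5 N,S-dimethyl-S-phenylsulfoximine; 6 3,4,5-tris(benzyloxy)benzaldehyde
Product: 10 N-methyl-S-phenyl-S-{(E)-2-[3,4,5-tris(benzyloxy)phenyl]ethenyl}sulfoximine, via lithiated sulfoximine 7 (not isolated), via lithium alkoxide adduct 8 (not isolated), via methyl carbonate 9 (not isolated)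
Conditions: n-BuLi, THF, −78 °C; 6; ClCO2Me, −78 °C to rt; DBU, rt
Reagents that add atoms: n-butyllithium, [Li]CCCC (lithium of 7 and 8 only); methyl chloroformate, COC(=O)Cl (carbonate of 9 only)
Why: Addition–elimination olefination of a lithiated sulfoximine (1,2-addition to the aldehyde, carbonate activation, base-induced E1cB elimination), which gives the conjugated E alkene on steric grounds and leaves the sulfur stereocentre untouched.

**Step 5**
Reactants: 10 N-methyl-S-phenyl-S-{(E)-2-[3,4,5-tris(benzyloxy)phenyl]ethenyl}sulfoximine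
Product: 11 (dimethylamino)(phenyl){(E)-2-[3,4,5-tris(benzyloxy)phenyl]ethenyl}sulfoxonium tetrafluoroborate
Conditions: Me3OBF4 (1.1 equiv), CH2Cl2, rt
Reagents that add atoms: trimethyloxonium tetrafluoroborate, C[O+](C)C.F[B-](F)(F)F
Why: N-Alkylation of the sulfoximine nitrogen, the most nucleophilic site of 10, by a trialkyloxonium salt, a known entry to alkenyl(dimethylamino)sulfoxonium salts that changes neither the sulfur configuration nor the alkene geometry.

**Step 6**
Reactants: 4 4,6-bis(benzyloxy)-2-hydroxy-3,5-dimethoxybenzaldehyde; 11 (dimethylamino)(phenyl){(E)-2-[3,4,5-tris(benzyloxy)phenyl]ethenyl}sulfoxonium tetrafluoroborate (the enantiomer that gives 14)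
Product: 14 (2R,3S,4S)-5,7-bis(benzyloxy)-3,4-epoxy-6,8-dimethoxy-2-[3,4,5-tris(benzyloxy)phenyl]chroman (oxirane trans to the 2-aryl group), via sulfoxonium ylide 12 (not isolated), via betaine 13 (not isolated)
Conditions: Cs2CO3 (1.1 equiv), 4 Å molecular sieves, CH2Cl2/MeCN, −20 °C to rt; filtration through basic Al2O3, used at once
Reagents that add atoms: none
Why: Proposed new method: the caesium phenoxide of 4 adds through O1 to the aryl-bearing β-carbon C2 of the cationic Michael acceptor 11, the (dimethylamino)sulfoxonium ylide 12 so formed attacks the neighbouring formyl carbon C4 through C3, and the alkoxide of betaine 13 displaces the sulfinamide from C3, so that O1–C2, C3–C4 and C3–O are made in one flask and the aldehyde oxygen ends on C3. The closest known reaction types are the epoxy-annulation of amino aldehydes and amino ketones with vinylsulfonium salts, the Johnson–Corey–Chaykovsky epoxidation with (dimethylamino)sulfoxonium ylides, and the phosphorus counterpart in which a salicylaldehyde phenoxide adds to a vinylphosphonium salt and closes to a 2H-chromene by intramolecular Wittig reaction; new are the β-aryl substituent, the phenoxide nucleophile and the transfer of chirality from sulfur. Ring C closes by a 6-exo-trig addition of the ylide carbon to the aldehyde and the oxirane by a 3-exo-tet substitution. C3 and C4 are fixed relative to each other because the displacement needs C4–O and C3–S antiperiplanar (trans-diaxial) and inverts C3, and C2 is fixed relative to them because only an equatorial aryl group avoids the 1,3-diaxial contact with the C4 alkoxide, which puts the oxirane on the face opposite to ring B. The absolute sense comes from the sulfur stereocentre: oxa-Michael addition and betaine formation are reversible, so the outcome is decided in the ring closure, where the sulfur group discriminates sterically between the diastereomeric betaines; its handedness is selected to favour the (2R,3R,4S)-betaine. The step needs O- instead of C-attack of the phenoxide, a single nucleophilic hydroxyl and epoxide formation instead of olefination, which are secured by the hexasubstituted ring A (no free ring carbon), the benzyl ethers on O5 and O7 and the use of sulfur in place of phosphorus.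

**Step 7**
Reactants: 14 (2R,3S,4S)-5,7-bis(benzyloxy)-3,4-epoxy-6,8-dimethoxy-2-[3,4,5-tris(benzyloxy)phenyl]chroman
Product: 16 (2R,3R)-5,7-bis(benzyloxy)-3-hydroxy-6,8-dimethoxy-2-[3,4,5-tris(benzyloxy)phenyl]chroman-4-one, via alkoxysulfonium triflate 15 (not isolated)
Conditions: DMSO (10 equiv)/TfOH (1.0 equiv) premixed, CH2Cl2, −40 °C; then i-Pr2NEt (3 equiv), −40 °C to rt
Reagents that add atoms: dimethyl sulfoxide, CS(C)=O (oxygen on C4); trifluoromethanesulfonic acid, OS(=O)(=O)C(F)(F)F (counter-ion of 15 only)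
Why: Kornblum-type oxidative epoxide opening (acid-assisted attack of DMSO at the benzylic carbon C4, then Swern-type collapse of the alkoxysulfonium salt with amine base), which is regioselective because only C4 is stabilised by ring A, keeps C2 and C3 as set in step 6 and deliberately erases C4 for its controlled reinstallation in step 9.

**Step 8**
Reactants: 16 (2R,3R)-5,7-bis(benzyloxy)-3-hydroxy-6,8-dimethoxy-2-[3,4,5-tris(benzyloxy)phenyl]chroman-4-one
Product: 17 (2R,3R)-3,5,7-trihydroxy-6,8-dimethoxy-2-(3,4,5-trihydroxyphenyl)chroman-4-one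
Conditions: H2 (1 atm), 10% Pd/C, EtOAc/MeOH, rt
Reagents that add atoms: none
Why: Catalytic hydrogenolysis of five aryl benzyl ethers under neutral conditions, done at the ketone stage so that no benzylic C4–O bond is exposed to palladium, with the vinylogous-ester type aryl ketone and the stereocentres C2 and C3 untouched.

**Step 9**
Reactants: 17 (2R,3R)-3,5,7-trihydroxy-6,8-dimethoxy-2-(3,4,5-trihydroxyphenyl)chroman-4-one
Product: 18 (2R,3S,4R)-6,8-dimethoxy-2-(3,4,5-trihydroxyphenyl)chroman-3,4,5,7-tetraol (target)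
Conditions: NaBH4 (excess), MeOH, 0 °C, argon; AcOH to pH 6 at 0 °C; acid-free chromatography on Sephadex LH-20
Reagents that add atoms: none
Why: Substrate-controlled 1,2-reduction of a 2,3-trans-dihydroflavonol with borohydride, in which axial hydride delivery to C4 of the half-chair with equatorial 2-aryl and 3-hydroxyl groups gives the equatorial 4-hydroxyl, that is the 2,3-trans-3,4-trans (4R) diol known for this substrate class.

**Compound list**
1 | 2,4,6-trihydroxybenzaldehyde | O=Cc1c(O)cc(O)cc1O | starting material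
2 | 2,4-bis(benzyloxy)-6-hydroxybenzaldehyde | O=Cc1c(O)cc(OCc2ccccc2)cc1OCc1ccccc1 | intermediate
3 | 2,4-bis(benzyloxy)-3,5-dibromo-6-hydroxybenzaldehyde | O=Cc1c(O)c(Br)c(OCc2ccccc2)c(Br)c1OCc1ccccc1 | intermediate
4 | 4,6-bis(benzyloxy)-2-hydroxy-3,5-dimethoxybenzaldehyde | O=Cc1c(O)c(OC)c(OCc2ccccc2)c(OC)c1OCc1ccccc1 | intermediate
5 | N,S-dimethyl-S-phenylsulfoximine (one enantiomer; sulfur drawn without its configuration here and in 7–13) | CS(=O)(=NC)c1ccccc1 | starting material
6 | 3,4,5-tris(benzyloxy)benzaldehyde | O=Cc1cc(OCc2ccccc2)c(OCc2ccccc2)c(OCc2ccccc2)c1 | starting material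
7 | S-(lithiomethyl)-N-methyl-S-phenylsulfoximine | [Li]CS(=O)(=NC)c1ccccc1 | intermediate
8 | lithium 2-(N-methyl-S-phenylsulfonimidoyl)-1-[3,4,5-tris(benzyloxy)phenyl]ethanolate (both carbinol epimers) | [Li+].[O-]C(CS(=O)(=NC)c1ccccc1)c1cc(OCc2ccccc2)c(OCc2ccccc2)c(OCc2ccccc2)c1 | intermediate
9 | methyl 2-(N-methyl-S-phenylsulfonimidoyl)-1-[3,4,5-tris(benzyloxy)phenyl]ethyl carbonate (both epimers) | COC(=O)OC(CS(=O)(=NC)c1ccccc1)c1cc(OCc2ccccc2)c(OCc2ccccc2)c(OCc2ccccc2)c1 | intermediate
10 | N-methyl-S-phenyl-S-{(E)-2-[3,4,5-tris(benzyloxy)phenyl]ethenyl}sulfoximine | c1(/C=C/S(=O)(=NC)c2ccccc2)cc(OCc2ccccc2)c(OCc2ccccc2)c(OCc2ccccc2)c1 | intermediate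
11 | (dimethylamino)(phenyl){(E)-2-[3,4,5-tris(benzyloxy)phenyl]ethenyl}sulfoxonium tetrafluoroborate | c1(/C=C/[S+](=O)(N(C)C)c2ccccc2)cc(OCc2ccccc2)c(OCc2ccccc2)c(OCc2ccccc2)c1.F[B-](F)(F)F | intermediate
12 | sulfoxonium ylide: (2R)-aryl ether of 4 at C2 with the carbanion on C3 next to sulfur | O=Cc1c(OCc2ccccc2)c(OC)c(OCc2ccccc2)c(OC)c1O[C@@H]([CH-][S+](=O)(N(C)C)c1ccccc1)c1cc(OCc2ccccc2)c(OCc2ccccc2)c(OCc2ccccc2)c1 | intermediate
13 | (2R,3R,4S)-betaine: chroman with 4-oxido and 3-[(dimethylamino)(oxo)(phenyl)sulfonio] groups trans-diaxial, 2-aryl equatorial | COc1c(OCc3ccccc3)c(OC)c2c(c1OCc1ccccc1)[C@H]([O-])[C@@H]([S+](=O)(N(C)C)c1ccccc1)[C@@H](c1cc(OCc3ccccc3)c(OCc3ccccc3)c(OCc3ccccc3)c1)O2 | intermediate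
14 | (2R,3S,4S)-5,7-bis(benzyloxy)-3,4-epoxy-6,8-dimethoxy-2-[3,4,5-tris(benzyloxy)phenyl]chroman | COc1c(OCc3ccccc3)c(OC)c2c(c1OCc1ccccc1)[C@@H]1O[C@@H]1[C@@H](c1cc(OCc3ccccc3)c(OCc3ccccc3)c(OCc3ccccc3)c1)O2 | intermediate
15 | (2R,3R,4R)-4-(dimethylsulfoniooxy)-3-hydroxy derivative, triflate salt (3,4-trans) | COc1c(OCc3ccccc3)c(OC)c2c(c1OCc1ccccc1)[C@@H](O[S+](C)C)[C@H](O)[C@@H](c1cc(OCc3ccccc3)c(OCc3ccccc3)c(OCc3ccccc3)c1)O2.[O-]S(=O)(=O)C(F)(F)F | intermediate
16 | (2R,3R)-5,7-bis(benzyloxy)-3-hydroxy-6,8-dimethoxy-2-[3,4,5-tris(benzyloxy)phenyl]chroman-4-one | COc1c(OCc3ccccc3)c(OC)c2c(c1OCc1ccccc1)C(=O)[C@H](O)[C@@H](c1cc(OCc3ccccc3)c(OCc3ccccc3)c(OCc3ccccc3)c1)O2 | intermediate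
17 | (2R,3R)-3,5,7-trihydroxy-6,8-dimethoxy-2-(3,4,5-trihydroxyphenyl)chroman-4-one | COc1c(O)c(OC)c2c(c1O)C(=O)[C@H](O)[C@@H](c1cc(O)c(O)c(O)c1)O2 | intermediate
18 | (2R,3S,4R)-6,8-dimethoxy-2-(3,4,5-trihydroxyphenyl)chroman-3,4,5,7-tetraol | COc1c(O)c(OC)c2c(c1O)[C@@H](O)[C@H](O)[C@@H](c1cc(O)c(O)c(O)c1)O2 | target

**Total step count:** 9
**Longest linear sequence:** 7 steps (1, 2, 3, 6, 7, 8, 9)

**Steps most likely to fail**

Step 6.
- What may go wrong: reversal of the oxa-Michael addition may outrun ring closure. Base may remove the vinylic proton and fragment the salt. Facial discrimination by sulfur may be weak. The electron-rich benzylic oxirane may ionise during handling.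
- Fallback (known chemistry), from 4 and 6, back at 14: Wittig reaction of 6 with Ph3P=CHCHO gives (E)-3-[3,4,5-tris(benzyloxy)phenyl]prop-2-enal F1. An iminium–enamine domino oxa-Michael/aldol condensation of 4 with F1 under (S)-2-[diphenyl(trimethylsilyloxy)methyl]pyrrolidine and a benzoic acid co-catalyst makes the same two bonds and gives (2R)-5,7-bis(benzyloxy)-6,8-dimethoxy-2-[3,4,5-tris(benzyloxy)phenyl]-2H-chromene-3-carbaldehyde F2. Tsuji–Wilkinson decarbonylation with RhCl(PPh3)3 removes the formyl group and gives (2S)-5,7-bis(benzyloxy)-6,8-dimethoxy-2-[3,4,5-tris(benzyloxy)phenyl]-2H-chromene F3 (same spatial arrangement; the descriptor changes by priority). Dimethyldioxirane then epoxidises C3=C4 on the face opposite to ring B and gives 14.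

Step 7.
- What may go wrong: a hydride shift after ionisation at C4 may compete with capture by DMSO. The oxirane may re-close when base is added. Acid may epimerise C2.
- Fallback, from 14, back at 16: buffered hydrolysis (THF/H2O, NaHCO3) opens the oxirane at C4 and gives (2R,3S)-5,7-bis(benzyloxy)-6,8-dimethoxy-2-[3,4,5-tris(benzyloxy)phenyl]chroman-3,4-diol F4, whose C4 configuration does not matter. Chemoselective oxidation of the benzylic alcohol with activated MnO2 in CH2Cl2 then gives 16.

Step 3.
- What may go wrong: hydrodebromination, incomplete exchange at the bromide flanked by two benzyloxy groups, and cleavage of a benzyl ether by methoxide.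
- Fallback, from 3, back at 4: benzylation of the free hydroxyl (BnBr, K2CO3) gives 2,4,6-tris(benzyloxy)-3,5-dibromobenzaldehyde F5. HC(OMe)3 with catalytic TsOH gives 1,3,5-tris(benzyloxy)-2,4-dibromo-6-(dimethoxymethyl)benzene F6. Double bromine–lithium exchange (t-BuLi, THF, −78 °C), borylation with B(OMe)3 and oxidation with H2O2/NaOH give 2,4,6-tris(benzyloxy)-5-(dimethoxymethyl)benzene-1,3-diol F7. O-Methylation (MeI, K2CO3) gives 1,3,5-tris(benzyloxy)-2-(dimethoxymethyl)-4,6-dimethoxybenzene F8. Dilute HCl in THF frees 2,4,6-tris(benzyloxy)-3,5-dimethoxybenzaldehyde F9. MgBr2·OEt2 then removes one of the two equivalent ortho benzyl groups by chelation to the formyl oxygen and gives 4.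

**Further compounds**
F1 | step 6 | (E)-3-[3,4,5-tris(benzyloxy)phenyl]prop-2-enal | O=C/C=C/c1cc(OCc2ccccc2)c(OCc2ccccc2)c(OCc2ccccc2)c1
F2 | step 6 | (2R)-5,7-bis(benzyloxy)-6,8-dimethoxy-2-[3,4,5-tris(benzyloxy)phenyl]-2H-chromene-3-carbaldehyde | COc1c(OCc3ccccc3)c(OC)c2c(c1OCc1ccccc1)C=C(C=O)[C@@H](c1cc(OCc3ccccc3)c(OCc3ccccc3)c(OCc3ccccc3)c1)O2
F3 | step 6 | (2S)-5,7-bis(benzyloxy)-6,8-dimethoxy-2-[3,4,5-tris(benzyloxy)phenyl]-2H-chromene | COc1c(OCc3ccccc3)c(OC)c2c(c1OCc1ccccc1)C=C[C@@H](c1cc(OCc3ccccc3)c(OCc3ccccc3)c(OCc3ccccc3)c1)O2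
F4 | step 7 | (2R,3S)-5,7-bis(benzyloxy)-6,8-dimethoxy-2-[3,4,5-tris(benzyloxy)phenyl]chroman-3,4-diol (C4 either configuration) | COc1c(OCc3ccccc3)c(OC)c2c(c1OCc1ccccc1)C(O)[C@H](O)[C@@H](c1cc(OCc3ccccc3)c(OCc3ccccc3)c(OCc3ccccc3)c1)O2
F5 | step 3 | 2,4,6-tris(benzyloxy)-3,5-dibromobenzaldehyde | O=Cc1c(OCc2ccccc2)c(Br)c(OCc2ccccc2)c(Br)c1OCc1ccccc1
F6 | step 3 | 1,3,5-tris(benzyloxy)-2,4-dibromo-6-(dimethoxymethyl)benzene | COC(OC)c1c(OCc2ccccc2)c(Br)c(OCc2ccccc2)c(Br)c1OCc1ccccc1
F7 | step 3 | 2,4,6-tris(benzyloxy)-5-(dimethoxymethyl)benzene-1,3-diol | COC(OC)c1c(OCc2ccccc2)c(O)c(OCc2ccccc2)c(O)c1OCc1ccccc1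
F8 | step 3 | 1,3,5-tris(benzyloxy)-2-(dimethoxymethyl)-4,6-dimethoxybenzene | COC(OC)c1c(OCc2ccccc2)c(OC)c(OCc2ccccc2)c(OC)c1OCc1ccccc1
F9 | step 3 | 2,4,6-tris(benzyloxy)-3,5-dimethoxybenzaldehyde | O=Cc1c(OCc2ccccc2)c(OC)c(OCc2ccccc2)c(OC)c1OCc1ccccc1
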